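(The readings come from a simulation for an exercise; scatter was added.)

Midnight looks nearly like the eta run: it has the same starting material, protic impurity and solid, but 0.300 M of first nucleophile in place of 0.60 M, and 40 °C in place of 0 °C. Autumn has midnight's charges and warms after the feed.

common to all: starting material 0.30 M

| run | first nucleophile | protic impurity | solid second nucleophile | temperature | remark | time |
|---|---|---|---|---|---|---|
| eta | 0.60 M (fed, over 30 s) | 0.060 M | 0.30 M | 0 °C | run made earlier; the fed solution adds 0.25 times the starting volume |  |
| midnight | 0.300 M (fed, over 30 s) | 0.0600 M | 0.300 M |  | at 40 °C throughout; the fed solution adds 0.25 times the starting volume | 60 min |
| autumn | 0.300 M (fed, over 30 s) | 0.0600 M | 0.300 M |  | at 0 °C until 30 s, from then on at 40 °C; the fed solution adds 0.25 times the starting volume | 15 min |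

- eta (time / min: target / %, other capture product / %, over-reaction product / %): 0.333: 7, 0, 1; 0.667: 13, 0, 1; 1.33: 23, 1, 2; 2.50: 37, 4, 6; 5.00: 43, 7, 21

(standard deviation of a reading: 1.5 percentage points)

- charges are per starting volume, the dose included; the dosed solution carries all of it
- at the start none of the solid second nucleophile is in solution
- the earlier runs do not show what temperature does; that part of a forecast is a guess

* which of the two ends with the higher share of target in all that became target or other capture product or over-reaction product ("neither" if they lie within 2 percentage points) (midnight / autumn / neither)
* share of target in all that became target or other capture product or over-reaction product, midnight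
* share of target in all that became target or other capture product or over-reaction product, autumn

Read eta first. Between 2.50 min and 5.00 min the over-reaction product gained 15 percentage points and target 6 points, so in those readings the over-reaction product was growing faster. You need not chase those rates to the end. Freeze the amounts and count instead.

This is my own reckoning, and it starts from a guess at who goes where. Suppose each other capture product and each over-reaction product holds one second nucleophile, and each protic impurity destroys one. Suppose too that the flask finishes, with the starting material in the three products and the solid, the dissolved second nucleophile and the impurity used up. With A, D and H the charges of starting material, solid and impurity, D − H lands on products, and the rest of the starting material stays target: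

R = (A − D + H)/A = 20.0%

This R, the target remainder, is a mass balance on the second nucleophile, and under these suppositions it is the target share at the end. It holds no rate and no first nucleophile, and eta, midnight and autumn have the same A, D and H, so they share it.

At 5.00 min the readings put 0.0840 M in the two eta products that I count as holding second nucleophile, so this count leaves about 0.156 M still to place. In this count, eta's 43% of target, higher than R, is a passing value. By the readings, eta had also turned 71.0% of its starting material into products by then, and the asked times of 15 min and 60 min are longer, so I expect both flasks to finish. What the warmth does is a guess.

The forecast says 78% for midnight, 80% for autumn, and neither for the higher one, holding that “over-reaction should collapse to a few percent”. My 20.0% differs from both numbers, though I also answer neither.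

Midnight gives 19.5% and autumn 19.3%, so the answer is neither. At 60.0 min midnight holds 72.3% of over-reaction product. Its protic impurity still has 2.5% of its charge left, and counting just the spent part puts R at 19.5%.

    starting material ⇌ intermediate (K = 0.00910, k = 0.00440 /s, Ea = 68.0 kJ/mol, ΔH = −28.0 kJ/mol)
    first nucleophile + intermediate → target (k = 10.0 /M/s, Ea = 39.0 kJ/mol)
    second nucleophile + target → over-reaction product (k = 0.0310 /M/s, Ea = 65.0 kJ/mol)
    second nucleophile + intermediate → other capture product (k = 5.60 /M/s, Ea = 48.0 kJ/mol)
    solid second nucleophile ⇌ second nucleophile, rate k5*(cs5 - [second nucleophile]) while solid is left; crystals form when [second nucleophile] > cs5 (solubility = 0.130 M, k = 0.0120 /s)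
    second nucleophile + protic impurity → quenched reagent (k = 0.120 /M/s, Ea = 47.0 kJ/mol)
    (constants at 0 °C)

Now take midnight with 0.024 M of protic impurity: R gives 8.00%. The computed flask ends at 7.98%.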